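# Proposed synthesis of (2S,3R)-2,3-dihydro-3,3''-biapigenin (CNP0208264.1)

## Compound numbering

- **1** 2',4',6'-trihydroxyacetophenone
- **2** benzyl bromide
- **3** tri-O-benzyl ketone
- **4** lithium enolate of 3 (in the flask)
- **5** hexabenzyl 1,4-diketone
- **6** bis-phenol 1,4-diketone
- **7** 4-(benzyloxy)benzoyl chloride
- **8** bis(aroyl ester) diketone
- **9** bis(1,3-diketone) (in the flask)
- **10** hexa-O-benzyl 3,3''-biflavone
- **11** silyl enol ether (in the flask)
- **12** hexa-O-benzyl ether of the target
- **13** target

## Analysis of the target

Compound 13 is a flavanone (rings A, B, C) joined to a flavone (rings A'', B'', C'') by one bond between C3 of the flavanone and C3'' of the flavone. Its only stereocentres are C2 (S) and C3 (R) of ring C. H2 and H3 are anti, so the 4-hydroxyphenyl group on C2 and the flavonyl group on C3 are trans and can both be equatorial, which is the more stable relative arrangement. C3–H lies alpha to the C4 ketone and O1 lies beta to it, so base can epimerise C3 and can open ring C by retro-oxa-Michael reaction, which would erase C2. The six free phenols, four of them on phloroglucinol-type rings, are sensitive to oxidants and strong base. The C3–C3'' bond joins two carbons that each sit between an aryl-bearing C2 and a carbonyl C4, so coupling two finished heterocycles there would be a fully ortho-substituted union. The two halves differ only by the two hydrogens on C2 and C3, and the real difficulty is to make a hindered, nearly symmetrical dimer and then treat one half differently with absolute stereocontrol. The route rests on one feature: C4–C3–C3''–C4'' is a succinyl (1,4-dicarbonyl) unit with the same ring A/ring A'' aryl group at each end, and C2 and C2'' carry the same 4-hydroxyphenyl group, so 13 is the 2,3-dihydro derivative of a symmetrical 3,3''-biflavone.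

## Retrosynthetic reasoning

**13 to 12.** The six O–benzyl bonds are cut last. Benzyl ethers withstand amide bases, hydride transfer and mild acid, and they are removed by neutral hydrogenolysis, so the epimerisable C3 and the C2–O1 bond of 13 are not exposed to acid or base at the end. The forward step must cleave six aryl ethers without touching C2''=C3'' or the benzylic C2–O1 bond.

**12 to 10.** Removing the hydrogens on C2 and C3 deletes both stereocentres and gives 10, whose halves are identical. This turns an unsymmetrical dimer into a symmetrical one and postpones all stereochemistry to one step in which either half may react. The forward step must transfer hydride to C2 of one chromenone only, on one face under catalyst control, holding the product as enol derivative 11. Protonation of C3 under equilibrating conditions then gives the trans arrangement.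

**10 to 8 (through 9).** This is the central disconnection, and four bonds are cut. O1–C2 and O1''–C2'' are opened to give the phenol/aroyl ketone pairs of 9. C2–C3 and C2''–C3'' are then cut by returning each aroyl group from carbon to the neighbouring phenol oxygen, which gives 8. Cutting C3–C3'' instead would mean joining two fully substituted chromenone carbons. Cutting beside it leaves C3–C3'' as an unhindered CH2–CH2 bond of an open-chain diketone, and the aroyl groups are delivered intramolecularly. The gain is two rings and four skeletal bonds in one operation, by the same reaction run twice. The forward step must achieve two enolisations, two O-to-C acyl migrations and two ring closures, without furan formation from the 1,4-dicarbonyl array and without loss of benzyl ethers.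

**8 to 6 and 7.** The two ester C–O bonds are cut. Acid chloride 7 supplies ring B, ring B'' and the carbons C2 and C2''. The forward reaction is a plain phenol acylation that must stop at the ester.

**6 to 5.** The two hydroxyl groups next to the ketones are traced back to benzyl ethers. The central bond is best made by enolate oxidation, and a free phenoxide beside the enolate would itself be oxidised or would capture the oxidised alpha-carbon in a five-membered ring. All phenols are therefore carried through that step as ethers. The two ethers that flank the ketones can be removed afterwards because only they can chelate together with the carbonyl oxygen.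

**5 to 3 (through 4).** The central CH2–CH2 bond (the later C3–C3'' bond) is cut, which divides 5 into two identical molecules of methyl ketone 3. In the forward direction two molecules of 3 are deprotonated to enolate 4 and joined by oxidative dimerisation, each molecule supplying one half of 5. The bond is made while both carbons are still primary, which is the least hindered moment in the synthesis.

**3 to 1 and 2.** The three O–benzyl bonds are cut. Compound 1 already holds ring A with its three oxygens and the acetyl group that becomes C4 and C3.

## Alternatives that were turned down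

**Alternative 1:** Ring C is disconnected at C3–C4. The flavone half is present only as an open 1,3-diketone on C3, with the ring A'' phenol masked as a methoxymethyl ether.
- **Forward key step.** A chiral triazolylidene carbene with a tertiary amine converts the ring A aldehyde into an acyl-anion equivalent, which adds intramolecularly to the alkylidene diketone (Stetter reaction). The C2 centre of the open-chain precursor must equilibrate while one enantiomer cyclises. The product is (2S,3R)-5,7-bis(benzyloxy)-2-[4-(benzyloxy)phenyl]-3-{1-[4-(benzyloxy)phenyl]-3-[2,4-bis(benzyloxy)-6-(methoxymethoxy)phenyl]-1,3-dioxopropan-2-yl}chroman-4-one (A1). Acid would then remove the acetal and close ring C'' to reach 12.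
- **For.** Carbene-catalysed Stetter closure to chroman-4-ones is a ring-forming reaction class with reliable enantiocontrol. One catalyst handles both stereocentres, and no tetrasubstituted alkene has to be reduced. On precedent for the stereo-defining step it is stronger than the chosen route.
- **Against.** The aldehyde is flanked by two oxygen substituents, and the acceptor carbon (future C3) carries a branched aryl- and aryloxy-substituted carbon, so both reacting centres are hindered. The hydrogen on C2 is only vinylogously acidic, and inversion otherwise needs reversible loss of the aryloxide, so racemisation faster than cyclisation is not assured. A1 is a beta-aryloxy ketone with an acidic diketone methine, so the amine base can open ring C again and erode C2. The precursor of A1 needs an unsymmetrical 1,3-diketone, its condensation with an alpha-aryloxy aldehyde, and two differently protected ring A units.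
- **Comparison.** The chosen route reaches precursor 8 in four routine steps by using the identity of the halves. It accepts more risk in its stereo-defining step, which has a resolution fallback.

**Alternative 2:** Rings A and A'' are disconnected at C4a–C5 and C4a''–C5'', and ring C'' at O1''–C2''. Both phloroglucinol rings are built from open poly-beta-carbonyl chains.
- **Forward key step.** A magnesium alkoxide in its parent alcohol folds both triketo ester arms by Claisen condensation. The new phenoxide next to C4'' then displaces a methoxy group at C2'' to close the pyranone. The product is (E)-3-[4-(benzyloxy)phenyl]-2-{2-[4-(benzyloxy)phenyl]-5,7-dihydroxy-4-oxo-4H-chromen-3-yl}-1-(2,4,6-trihydroxyphenyl)prop-2-en-1-one (A2).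
- **For.** It is polyketide-like, forms three rings in one operation, and needs no protecting groups on rings A and A''. In protecting-group economy it is stronger than the chosen route, which carries six benzyl groups.
- **Against.** Each arm can also fold by aldol reaction to a resorcylate-type ring or close through oxygen to a pyranone, and both arms must fold correctly. The precursor of A2 has eight or more carbonyl groups, would need repeated acylation of polyanions, and would be hard to store. The effort builds rings that are bought ready-made in 1. A2 still has no stereocentre, and a chalcone with two free ortho phenols closes to the flavanone spontaneously, so C2 would form without control.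
- **Comparison.** The chosen route buys ring A, makes only the bonds that have to be made, and keeps a defined place for the asymmetric step.

**Alternative 3:** Ring C is disconnected at O1–C2. The flavone half is complete and the other half is an alpha-flavonyl 2'-hydroxychalcone.
- **Forward key step.** A bifunctional cinchona-alkaloid thiourea activates the phenol through its amine and the enone through hydrogen bonding. The phenol adds to C2 (oxa-Michael reaction) and C3 is protonated. The product is (2S,3R)-5,7-bis(benzyloxy)-3-{5,7-bis(benzyloxy)-2-[4-(benzyloxy)phenyl]-4-oxo-4H-chromen-3-yl}-2-[4-(benzyloxy)phenyl]-2,3-dihydro-4H-chromen-4-one (A3), which is identical with 12.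
- **For.** It forms directly the bond that makes C2 stereogenic, and C3 follows by equilibration. There is no mono- versus bis-reaction problem and no tetrasubstituted alkene to reduce. The stereo-defining step is closer to known chemistry than step 6 of the chosen route.
- **Against.** The well-behaved substrates of this catalysis carry an extra electron-withdrawing group on the alpha-carbon. Here the alpha-substituent is a bulky, twisted flavonyl group that lowers the electrophilicity of the enone and shields C2. The oxa-Michael addition is reversible, so the basic catalyst can drain the enantiomeric purity. The chalcone precursor of A3 is unsymmetrical: one CH2 group of a diketone such as 6 must be acylated and cyclised while the other is condensed with an aldehyde. That needs either a statistical half-reaction or separate construction of the halves.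
- **Comparison.** Both routes meet at the same penultimate compound. The chosen route gets there in six steps by doing every reaction twice until the last C–H bond-forming step, and its precursor 8 comes from routine reactions.

Key step: step 5

Assumption: the sense of induction of the copper hydride catalyst on a fully substituted flavone is not known in advance; the ligand enantiomer to be used in step 6 is the one found to deliver hydride to the required face of C2.

## Route

Step 1
Reactants: 1 2',4',6'-trihydroxyacetophenone; 2 benzyl bromide
Product: 3 1-[2,4,6-tris(benzyloxy)phenyl]ethan-1-one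
Conditions: BnBr (3.6 equiv), K2CO3 (4 equiv), DMF, 70 °C
Reagents that add atoms: benzyl bromide (2), BrCc1ccccc1
Why: Williamson etherification of all three phenols; the hydroxyl chelated to the ketone reacts last and needs the excess of 2 in warm DMF, and carbonate in a dipolar aprotic solvent favours O-alkylation over benzylation on ring carbon.

Step 2
Reactants: 3 1-[2,4,6-tris(benzyloxy)phenyl]ethan-1-one; 3 1-[2,4,6-tris(benzyloxy)phenyl]ethan-1-one (second molecule)
Product: 5 1,4-bis[2,4,6-tris(benzyloxy)phenyl]butane-1,4-dione, via lithium enolate 4 (not isolated)
Conditions: LiN(i-Pr)2 (1.05 equiv per ketone), THF, −78 °C; then CuCl2 (1.1 equiv per ketone), DMF, −78 °C → rt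
Reagents that add atoms: 1-[2,4,6-tris(benzyloxy)phenyl]ethan-1-one (3, second molecule), CC(=O)c1c(OCc2ccccc2)cc(OCc2ccccc2)cc1OCc1ccccc1
Why: Oxidative dimerisation of a ketone lithium enolate by divalent copper, a known reaction of aryl methyl ketones: two molecules of 3 are deprotonated to 4, one-electron oxidation gives an alpha-keto radical (or copper enolate), and two such units join at the primary carbon, so each molecule of 3 supplies one half of 5 and one hydrogen is lost from each methyl group. With all phenols capped there is no phenoxide that could be oxidised or could close onto the oxidised alpha-carbon to a benzofuranone.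

Step 3
Reactants: 5 1,4-bis[2,4,6-tris(benzyloxy)phenyl]butane-1,4-dione
Product: 6 1,4-bis[2,4-bis(benzyloxy)-6-hydroxyphenyl]butane-1,4-dione
Conditions: BCl3 (2.2 equiv), CH2Cl2, −78 °C; then H2O
Reagents that add atoms: none
Why: Chelation-directed ether cleavage: BCl3 binds the ketone oxygen together with one flanking benzyl ether, and chloride removes that benzyl group. The resulting six-membered boron chelate occupies the carbonyl, so the second ortho ether and the para ether are not activated at −78 °C with one equivalent per ketone.

Step 4
Reactants: 6 1,4-bis[2,4-bis(benzyloxy)-6-hydroxyphenyl]butane-1,4-dione; 7 4-(benzyloxy)benzoyl chloride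
Product: 8 1,4-bis{2,4-bis(benzyloxy)-6-{[4-(benzyloxy)benzoyl]oxy}phenyl}butane-1,4-dione
Conditions: 7 (2.4 equiv), Et3N (3 equiv), 4-(dimethylamino)pyridine (10 mol %), CH2Cl2, 0 °C → rt
Reagents that add atoms: 4-(benzyloxy)benzoyl chloride (7), O=C(Cl)c1ccc(OCc2ccccc2)cc1
Why: Acylation of both phenols by an acid chloride under nucleophilic catalysis; the amine base is too weak to enolise the ketones, so the acyl groups stay on oxygen and the diester can be isolated.

Step 5
Reactants: 8 1,4-bis{2,4-bis(benzyloxy)-6-{[4-(benzyloxy)benzoyl]oxy}phenyl}butane-1,4-dione
Product: 10 5,5',7,7'-tetrakis(benzyloxy)-2,2'-bis[4-(benzyloxy)phenyl]-4H,4'H-[3,3'-bichromene]-4,4'-dione, via bis(1,3-diketone) 9 (not isolated)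
Conditions: LiN(SiMe3)2 (6 equiv), THF, −78 → 0 °C; AcOH quench, evaporate; then H2SO4 (cat.), AcOH, 60 °C
Reagents that add atoms: none
Why: LiN(SiMe3)2 turns each CH2 of 8 into a lithium enolate whose carbon attacks the carbonyl of the aryl ester on its own ring through a six-membered cyclic arrangement; the tetrahedral intermediate collapses with release of the phenoxide, so each aroyl group ends on C3 or C3'' (intramolecular Claisen acylation, the Baker–Venkataraman rearrangement) and 9 forms as its polyanion. The excess of base is needed because the first 1,3-diketone is deprotonated at once and the second enolisation takes place beside that diketonate; as both aroyl groups are the same, a transfer across the molecule through the seven-membered alternative would give the same 9. After the quench, H2SO4 in AcOH lets each phenol add to the aroyl carbonyl carbon that becomes C2 or C2'' (6-exo-trig, oxygen on carbon), and loss of water from the hemiketal gives the aromatic 4-pyranone, so ring C and ring C'' are closed by the same 6-exo-trig mode. The closest known reaction type is the Baker–Venkataraman rearrangement and acid cyclodehydration of alpha-substituted 2'-aroyloxyaryl ketones to 3-substituted flavones, run here at both ends of one molecule. No stereocentre is formed: the two methine centres of 9 are labile and disappear, and the C3–C3'' axis of 10 is left uncontrolled because the target does not hold it as a stereogenic element. The step needs C- and not O-acylation, which the intramolecular six-membered geometry secures, and it needs phenol closure to outrun furan formation from the 1,4-dicarbonyl pairs of 9, which is expected because each phenol is held beside its aroyl carbonyl and is a better nucleophile than an enol oxygen. The benzyl ethers peri to C4 and C4'' are the most acid-sensitive groups, hence only catalytic H2SO4 and 60 °C at most.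

Step 6
Reactants: 10 5,5',7,7'-tetrakis(benzyloxy)-2,2'-bis[4-(benzyloxy)phenyl]-4H,4'H-[3,3'-bichromene]-4,4'-dione
Product: 12 (2S,3R)-5,7-bis(benzyloxy)-3-{5,7-bis(benzyloxy)-2-[4-(benzyloxy)phenyl]-4-oxo-4H-chromen-3-yl}-2-[4-(benzyloxy)phenyl]-2,3-dihydro-4H-chromen-4-one, via silyl enol ether 11 (not isolated)
Conditions: Cu(OAc)2 (5 mol %), 5,5'-bis[bis(3,5-di-tert-butyl-4-methoxyphenyl)phosphino]-4,4'-bi-1,3-benzodioxole (5.5 mol %, the enantiomer that gives the 2S flavanone 12), (EtO)2MeSiH (1.2 equiv), toluene, 0 °C → rt; then AcOH, THF–H2O, rt
Reagents that add atoms: none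
Why: Proposed new method: the phosphine-bound copper hydride should add hydride to C2 of one of the two equivalent chromenone units of 10 on the face chosen by the ligand, and the copper enolate is silylated by the silane to 11, which regenerates the hydride and hides the new ketone from 1,2-reduction; the closest known reaction type is the copper hydride-catalysed enantioselective 1,4-reduction of beta,beta-disubstituted enones and 2-substituted chromen-4-ones, not yet shown on a fully substituted flavone C2=C3 bond, and the bulky aryl groups on phosphorus are chosen because they give the most active hydride for hindered acceptors. C2 (S) is set by the ligand; C3 is protonated when aqueous acetic acid hydrolyses 11 and equilibrates through the enol to the 2,3-trans arrangement (3R), in which the aryl and flavonyl groups are both equatorial. The limited amount of silane and the absence of an alcohol are meant to stop the reaction after one hydride transfer.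

Step 7
Reactants: 12 (2S,3R)-5,7-bis(benzyloxy)-3-{5,7-bis(benzyloxy)-2-[4-(benzyloxy)phenyl]-4-oxo-4H-chromen-3-yl}-2-[4-(benzyloxy)phenyl]-2,3-dihydro-4H-chromen-4-one
Product: 13 (2S,3R)-5,7-dihydroxy-3-[5,7-dihydroxy-2-(4-hydroxyphenyl)-4-oxo-4H-chromen-3-yl]-2-(4-hydroxyphenyl)-2,3-dihydro-4H-chromen-4-one
Conditions: H2 (1 atm), Pd/C (10%), THF–MeOH, rt
Reagents that add atoms: none
Why: Hydrogenolysis of six aryl benzyl ethers over palladium under neutral conditions; the tetrasubstituted C2''=C3'' bond and the ketones are not expected to be reduced at room temperature and one atmosphere. No acid or base is present that could enolise C3 or open ring C, so both stereocentres are kept.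

## Compound list

1 | 2',4',6'-trihydroxyacetophenone | CC(=O)c1c(O)cc(O)cc1O | starting material
2 | benzyl bromide | BrCc1ccccc1 | starting material
3 | 1-[2,4,6-tris(benzyloxy)phenyl]ethan-1-one | CC(=O)c1c(OCc2ccccc2)cc(OCc2ccccc2)cc1OCc1ccccc1 | intermediate
4 | lithium 1-[2,4,6-tris(benzyloxy)phenyl]ethen-1-olate | [Li]OC(=C)c1c(OCc2ccccc2)cc(OCc2ccccc2)cc1OCc1ccccc1 | intermediate (not isolated)
5 | 1,4-bis[2,4,6-tris(benzyloxy)phenyl]butane-1,4-dione | O=C(CCC(=O)c1c(OCc2ccccc2)cc(OCc2ccccc2)cc1OCc1ccccc1)c1c(OCc2ccccc2)cc(OCc2ccccc2)cc1OCc1ccccc1 | intermediate
6 | 1,4-bis[2,4-bis(benzyloxy)-6-hydroxyphenyl]butane-1,4-dione | O=C(CCC(=O)c1c(O)cc(OCc2ccccc2)cc1OCc1ccccc1)c1c(O)cc(OCc2ccccc2)cc1OCc1ccccc1 | intermediate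
7 | 4-(benzyloxy)benzoyl chloride | O=C(Cl)c1ccc(OCc2ccccc2)cc1 | starting material
8 | 1,4-bis{2,4-bis(benzyloxy)-6-{[4-(benzyloxy)benzoyl]oxy}phenyl}butane-1,4-dione | O=C(CCC(=O)c1c(OC(=O)c2ccc(OCc3ccccc3)cc2)cc(OCc2ccccc2)cc1OCc1ccccc1)c1c(OC(=O)c2ccc(OCc3ccccc3)cc2)cc(OCc2ccccc2)cc1OCc1ccccc1 | intermediate
9 | 2,3-bis[2,4-bis(benzyloxy)-6-hydroxybenzoyl]-1,4-bis[4-(benzyloxy)phenyl]butane-1,4-dione (methine centres labile, not defined) | O=C(c1ccc(OCc2ccccc2)cc1)C(C(=O)c1c(O)cc(OCc2ccccc2)cc1OCc1ccccc1)C(C(=O)c1ccc(OCc2ccccc2)cc1)C(=O)c1c(O)cc(OCc2ccccc2)cc1OCc1ccccc1 | intermediate (not isolated)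
10 | 5,5',7,7'-tetrakis(benzyloxy)-2,2'-bis[4-(benzyloxy)phenyl]-4H,4'H-[3,3'-bichromene]-4,4'-dione | O=c1c(-c2c(-c3ccc(OCc4ccccc4)cc3)oc3cc(OCc4ccccc4)cc(OCc4ccccc4)c3c2=O)c(-c2ccc(OCc3ccccc3)cc2)oc2cc(OCc3ccccc3)cc(OCc3ccccc3)c12 | intermediate
11 | 5,7-bis(benzyloxy)-2-[4-(benzyloxy)phenyl]-3-{(2R)-5,7-bis(benzyloxy)-2-[4-(benzyloxy)phenyl]-4-{[diethoxy(methyl)silyl]oxy}-2H-chromen-3-yl}-4H-chromen-4-one (same spatial arrangement at C2 as in 12; the descriptor changes because C3 is sp2) | CCO[Si](C)(OCC)OC1=C(c2c(-c3ccc(OCc4ccccc4)cc3)oc3cc(OCc4ccccc4)cc(OCc4ccccc4)c3c2=O)[C@@H](c2ccc(OCc3ccccc3)cc2)Oc2cc(OCc3ccccc3)cc(OCc3ccccc3)c12 | intermediate (not isolated)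
12 | (2S,3R)-5,7-bis(benzyloxy)-3-{5,7-bis(benzyloxy)-2-[4-(benzyloxy)phenyl]-4-oxo-4H-chromen-3-yl}-2-[4-(benzyloxy)phenyl]-2,3-dihydro-4H-chromen-4-one | O=C1c2c(OCc3ccccc3)cc(OCc3ccccc3)cc2O[C@H](c2ccc(OCc3ccccc3)cc2)[C@H]1c1c(-c2ccc(OCc3ccccc3)cc2)oc2cc(OCc3ccccc3)cc(OCc3ccccc3)c2c1=O | intermediate
13 | (2S,3R)-5,7-dihydroxy-3-[5,7-dihydroxy-2-(4-hydroxyphenyl)-4-oxo-4H-chromen-3-yl]-2-(4-hydroxyphenyl)-2,3-dihydro-4H-chromen-4-one | O=C1c2c(O)cc(O)cc2O[C@H](c2ccc(O)cc2)[C@H]1c1c(-c2ccc(O)cc2)oc2cc(O)cc(O)c2c1=O | target

## Step count and least certain steps

Total step count: 7. Longest linear sequence: 7 steps, from 1 to 13.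

**Step 6 (Proposed new method).**
- **What may go wrong.** Hydride transfer to C2 may be slow or fail, because this beta-carbon is fully substituted and electron-rich and its neighbour C3 carries the second chromenone. A second hydride transfer to the other chromenone, or 1,2-reduction, may compete. Facial discrimination may be insufficient. If rotation about C3–C3'' in 10 is slow, 10 is a pair of atropisomers; the catalyst then meets a matched and a mismatched substrate, and both converge on 12 only if ligand control at C2 dominates. Ring opening during the C3 equilibration would erode C2.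
- **Fallback (known chemistry), from 10 back to 12.** Conjugate hydride addition to 10 with LiBH(s-Bu)3 (1.05 equiv, THF, −78 °C), followed by acetic acid protonation and equilibration of C3, should give the trans racemate. This is an equimolar mixture of 12 and its antipode, (2R,3S)-5,7-bis(benzyloxy)-3-{5,7-bis(benzyloxy)-2-[4-(benzyloxy)phenyl]-4-oxo-4H-chromen-3-yl}-2-[4-(benzyloxy)phenyl]-2,3-dihydro-4H-chromen-4-one F1. The anionic enolate formed after the first addition disfavours a second one. The enantiomers are separated by preparative chromatography on a polysaccharide carbamate chiral stationary phase, and the route is rejoined at 12.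

**Step 5 (key step).**
- **What may go wrong.** The second acyl transfer may stall, because the second enolisation has to occur next to an existing diketonate. Acid may close a furan from the 1,4-dicarbonyl array. The benzyl ethers peri to the carbonyl groups may be partly lost in acid; if that is the only defect, re-benzylation of the crude product with 2 and K2CO3 restores 10.
- **Fallback, from 1 (with 2 and 7) back to 10.** The fallback forms the C3–C3'' bond last instead of first. Compound 1 is benzylated only twice (2, 2.1 equiv, K2CO3, acetone, reflux; the chelated hydroxyl stays free) to 1-[2,4-bis(benzyloxy)-6-hydroxyphenyl]ethan-1-one F2. Acylation of F2 with 7 (Et3N, 4-(dimethylamino)pyridine, CH2Cl2) gives 2-acetyl-3,5-bis(benzyloxy)phenyl 4-(benzyloxy)benzoate F3. LiN(SiMe3)2 rearranges F3 to 1-[2,4-bis(benzyloxy)-6-hydroxyphenyl]-3-[4-(benzyloxy)phenyl]propane-1,3-dione F4, and H2SO4 in AcOH closes F4 to 5,7-bis(benzyloxy)-2-[4-(benzyloxy)phenyl]-4H-chromen-4-one F5. Lithiation of F5 at C3 with LiN(i-Pr)2 and quenching with iodine gives 5,7-bis(benzyloxy)-2-[4-(benzyloxy)phenyl]-3-iodo-4H-chromen-4-one F6. Ullmann homocoupling of two molecules of F6 with copper powder in hot DMF then gives 10.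

**Step 2.**
- **What may go wrong.** Alpha-chlorination of the enolate by CuCl2, or proton transfer and incomplete oxidation, may take the place of coupling.
- **Fallback, from 3 back to 5.** The bond is made by polar alkylation instead of radical coupling. Compound 3 is converted with Me3SiOTf and Et3N to {1-[2,4,6-tris(benzyloxy)phenyl]ethenyl}oxy(trimethyl)silane F7. N-Bromosuccinimide at −78 °C converts F7 to 2-bromo-1-[2,4,6-tris(benzyloxy)phenyl]ethan-1-one F8; the enol ether reacts faster than the aromatic ring. The zinc enolate of a second portion of 3 (ZnCl2, Et2NH, t-BuOH, toluene) is then alkylated by F8 to give 5.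

**Step 3.**
- **What may go wrong.** Further benzyl ethers may be cleaved, or the released benzyl group may be transferred to the electron-rich ring carbons.
- **Fallback, from 5 back to 6.** All six benzyl groups of 5 are removed by hydrogenolysis (H2, Pd/C) to give 1,4-bis(2,4,6-trihydroxyphenyl)butane-1,4-dione F9. F9 is benzylated four times with 2 (4.2 equiv, K2CO3, acetone, reflux). The hydroxyl on each ring that is hydrogen-bonded to the ketone reacts last and stays free, which gives 6.

## Further compounds

F1 | step 6 | (2R,3S)-5,7-bis(benzyloxy)-3-{5,7-bis(benzyloxy)-2-[4-(benzyloxy)phenyl]-4-oxo-4H-chromen-3-yl}-2-[4-(benzyloxy)phenyl]-2,3-dihydro-4H-chromen-4-one | O=C1c2c(OCc3ccccc3)cc(OCc3ccccc3)cc2O[C@@H](c2ccc(OCc3ccccc3)cc2)[C@@H]1c1c(-c2ccc(OCc3ccccc3)cc2)oc2cc(OCc3ccccc3)cc(OCc3ccccc3)c2c1=O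
F2 | step 5 | 1-[2,4-bis(benzyloxy)-6-hydroxyphenyl]ethan-1-one | CC(=O)c1c(O)cc(OCc2ccccc2)cc1OCc1ccccc1
F3 | step 5 | 2-acetyl-3,5-bis(benzyloxy)phenyl 4-(benzyloxy)benzoate | CC(=O)c1c(OC(=O)c2ccc(OCc3ccccc3)cc2)cc(OCc2ccccc2)cc1OCc1ccccc1
F4 | step 5 | 1-[2,4-bis(benzyloxy)-6-hydroxyphenyl]-3-[4-(benzyloxy)phenyl]propane-1,3-dione | O=C(CC(=O)c1c(O)cc(OCc2ccccc2)cc1OCc1ccccc1)c1ccc(OCc2ccccc2)cc1
F5 | step 5 | 5,7-bis(benzyloxy)-2-[4-(benzyloxy)phenyl]-4H-chromen-4-one | O=c1cc(-c2ccc(OCc3ccccc3)cc2)oc2cc(OCc3ccccc3)cc(OCc3ccccc3)c12
F6 | step 5 | 5,7-bis(benzyloxy)-2-[4-(benzyloxy)phenyl]-3-iodo-4H-chromen-4-one | O=c1c(I)c(-c2ccc(OCc3ccccc3)cc2)oc2cc(OCc3ccccc3)cc(OCc3ccccc3)c12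
F7 | step 2 | {1-[2,4,6-tris(benzyloxy)phenyl]ethenyl}oxy(trimethyl)silane | C=C(O[Si](C)(C)C)c1c(OCc2ccccc2)cc(OCc2ccccc2)cc1OCc1ccccc1
F8 | step 2 | 2-bromo-1-[2,4,6-tris(benzyloxy)phenyl]ethan-1-one | O=C(CBr)c1c(OCc2ccccc2)cc(OCc2ccccc2)cc1OCc1ccccc1
F9 | step 3 | 1,4-bis(2,4,6-trihydroxyphenyl)butane-1,4-dione | O=C(CCC(=O)c1c(O)cc(O)cc1O)c1c(O)cc(O)cc1O
A1 | alternative 1 | (2S,3R)-5,7-bis(benzyloxy)-2-[4-(benzyloxy)phenyl]-3-{1-[4-(benzyloxy)phenyl]-3-[2,4-bis(benzyloxy)-6-(methoxymethoxy)phenyl]-1,3-dioxopropan-2-yl}chroman-4-one | O=C1c2c(OCc3ccccc3)cc(OCc3ccccc3)cc2O[C@H](c2ccc(OCc3ccccc3)cc2)[C@H]1C(C(=O)c1ccc(OCc2ccccc2)cc1)C(=O)c1c(OCOC)cc(OCc2ccccc2)cc1OCc1ccccc1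
A2 | alternative 2 | (E)-3-[4-(benzyloxy)phenyl]-2-{2-[4-(benzyloxy)phenyl]-5,7-dihydroxy-4-oxo-4H-chromen-3-yl}-1-(2,4,6-trihydroxyphenyl)prop-2-en-1-one | O=C(c1c(O)cc(O)cc1O)/C(=C/c1ccc(OCc2ccccc2)cc1)c1c(-c2ccc(OCc3ccccc3)cc2)oc2cc(O)cc(O)c2c1=O
A3 | alternative 3 | (2S,3R)-5,7-bis(benzyloxy)-3-{5,7-bis(benzyloxy)-2-[4-(benzyloxy)phenyl]-4-oxo-4H-chromen-3-yl}-2-[4-(benzyloxy)phenyl]-2,3-dihydro-4H-chromen-4-one | O=C1c2c(OCc3ccccc3)cc(OCc3ccccc3)cc2O[C@H](c2ccc(OCc3ccccc3)cc2)[C@H]1c1c(-c2ccc(OCc3ccccc3)cc2)oc2cc(OCc3ccccc3)cc(OCc3ccccc3)c2c1=O
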